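**Compound numbers used throughout** (full names and SMILES are in the list after the steps)

1 pentan-3-one · 2 silyl enol ether of 1 · 3 malonyl dichloride · 4 acid chloride formed in the flask · 5 6-ethyl-4-hydroxy-5-methylpyran-2-one · 6 N,N-dimethylmethyleneiminium iodide · 7 Mannich salt of 5 · 8 4-hydroxy-6-methylpyran-2-one · 9 methyl 3-methylbut-2-enoate · 10 pyranone with the acylmethyl arm · 11 methylidene pyrandione formed in the flask · 12 methylene-linked bis-pyranone · 13 triketo ester formed in the flask · 14 acylphloroglucinol with ring A complete · 15 bis-silyl ether of 14 · 16 aryl iodide · 17 (E)-styrylstannane · 18 chalcone · 19 silylated (S)-flavanone · 20 target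

## Analysis of the target

The target is a (2S)-flavanone: benzene ring A is fused through C4a and C8a to the dihydropyranone ring C (O1, C2, C3, C4), and C2 carries the phenyl ring B. Ring A is fully substituted: C5–OH, C6 bearing a CH2 group that leads to C3 of a 6-ethyl-4-hydroxy-5-methylpyran-2-one, C7–OH, and C8 bearing a 3-methylbut-2-enoyl group, beside O1 and the C4 carbonyl. C2 is the only stereocentre; it is benzylic, bonded to O1 and β to the C4 ketone, so its configuration is lost whenever ring C opens by retro-oxa-Michael reaction, which base or acid can bring about. The sensitive groups are four: the β,β-dimethyl enone at C8, which an ortho hydroxyl can attack to give a 2,2-dimethylchromanone; the methylene bridge between two electron-rich rings, which acid or hot base can cleave; the enolic lactone; and the air-sensitive polyphenol. The difficulty lies in ring A: three different carbon substituents and three oxygens must stand in a fixed order, and stepwise electrophilic substitution of a trihydroxybenzene would need choices between nearly equivalent positions and Lewis-acid acylations that the enone does not survive. The strategy rests on the triad C6–C7–C8 of ring A. A methylene-bearing carbon, an oxygenated carbon and an acyl-bearing carbon in a row are what C3, C2 and the side-chain carbon of a 3-substituted 6-(acylmethyl)-4-hydroxypyran-2-one become when that heterocycle is opened and closed again through carbon; ring A and such a pyranone are isomers.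

## Retrosynthetic reasoning

**20 ⇐ 19.** The last disconnection only removes two tert-butyldimethylsilyl groups, one on the C5 oxygen and one on the enol oxygen of the pyranone. The first leaves a single free hydroxyl beside the carbon that becomes C4a, which settles the direction of ring-C closure. The second masks an enol of carboxylic-acid strength that would neutralise a basic catalyst. The forward step must free both oxygens without base strong enough to open ring C or to push the C7 hydroxyl onto the enone.

**19 ⇐ 18.** Ring C is cut at O1–C2. This is the bond of a flavanone that forms and breaks most easily, and C2 is the only stereocentre; making it last means C2 never meets the strongly basic or heated steps. The forward reaction is an intramolecular oxa-Michael addition of the C8a hydroxyl to the cinnamoyl group of 18 and has to choose one face of the β-carbon. The other hydroxyl ortho to the cinnamoyl group is silylated, so neither the regioisomeric closure nor the fast uncatalysed closure of a doubly ortho-hydroxylated chalcone is open.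

**18 ⇐ 16 + 17.** The cinnamoyl group is cut on both sides of its carbonyl carbon, at C4a–C4 and C4–C3. A Friedel–Crafts acylation with a cinnamoyl electrophile would make the same ketone in one step, but the Lewis acid it needs would close an ortho hydroxyl onto the enone of 14 and can cleave the methylene bridge. Taking the carbonyl carbon from a one-carbon insertion between the aryl iodide 16 and the alkenylstannane 17 under palladium catalysis reaches 18 without acid or base, with the E double bond delivered intact.

**16 ⇐ 15 ⇐ 14.** The iodine goes onto the one unsubstituted carbon of ring A, so no choice of position arises. Before that, the two most acidic hydroxyls of 14 are silylated: the pyranone enol and the ring-A hydroxyl para to the ketone (the future C5–OH). The two hydroxyls ortho to the ketone are less acidic and hydrogen-bonded, and the selectivity relies on that difference.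

**14 ⇐ 12 (key disconnection).** Ring A is cut at the C7–C8 bond, and the C7 oxygen is traced back to a lactone carbonyl; 14 is an isomer of the bis-pyranone 12. In 12 the carbon that becomes C6 is C3 of a pyranone and already bears the bridge. The carbon that becomes C8 is the side-chain methylene and already bears the acyl group. The carbon that becomes C4a is the unsubstituted C5 of that pyranone. The gain is that the whole substitution order of ring A is laid down in a precursor made by ordinary enolate chemistry, and no arene has to be acylated with the sensitive unsaturated acid. The forward reaction must open the right lactone, close through carbon onto the former lactone carbonyl (Claisen) and not onto the terminal ketone (aldol), and leave the enone, the bridge and the second pyranone alone.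

**12 ⇐ 7 + 10.** The bridge is cut between its CH2 and C3 of the arm-bearing pyranone. If a free one-carbon electrophile were added to a mixture of 5 and 10, both pyranones would react alike at C3 and three dimers would result. The one-carbon unit is therefore fixed on 5 first, as the Mannich salt 7; base then releases the methylidene dione 11 from 7 in the presence of 10, whose C3 enolate adds to it.

**10 ⇐ 8 + 9.** The arm is cut between its methylene and its ketone carbon. The methylene is the C6 methyl group of 8, the only nucleophilic carbon of the dianion of 8, and the ketone with its alkene comes from ester 9, so one Claisen-type acylation builds the whole arm.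

**7 ⇐ 5 + 6; 5 ⇐ 2 + 3; 2 ⇐ 1.** Salt 7 is the Mannich adduct of 5 and the iminium salt 6 at C3, the only free ring carbon of 5. Pyranone 5 is cut at C4–C5 and at the lactone C–O bond into the silyl enol ether 2 and the diacid chloride 3. Because 1 is symmetric, the ethyl group at C6 and the methyl group at C5 come from its two halves and no regiochemical question arises.

## Alternatives that were turned down

**Alternative 1:** Ring C is cut at C4–C4a. In the forward direction the carboxyl group of the aryloxy acid A1, activated as a mixed anhydride, acylates the ring carbon ortho to the ether oxygen (intramolecular Friedel–Crafts acylation) and gives the 6-formylflavanone A2.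
- For it: C2 is set in an open-chain ether before any ring is closed. The two positions ortho to the ether oxygen of A1 are equivalent, so the closure has no regiochemical question. The formyl group of A2 is a ready handle for the bridge, by reductive alkylation of 5.
- Against it: the benzylic C–O bond of A1 lies β to the activated carboxyl, so elimination to a cinnamic acid and a phenol competes under the acidic conditions and erodes the configuration. The free phenols are acylated by the activating agent. A2 still lacks the C8 acyl group, which would have to be put on by Friedel–Crafts acylation with the unsaturated acid on a flavanone with free ortho hydroxyls, the conditions under which the enone closes to a dimethylchromanone and ring C opens.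
- Comparison: on the certainty of the stereocentre this alternative is the stronger one. The chosen strategy offers instead a ring A whose C6 methylene and C8 enone are there by construction, with no electrophilic acylation by the enone acid at any stage, at the price of building ring C last.

**Alternative 2:** The C8 acyl group is cut on both sides of its carbonyl carbon. In the forward direction the C8 iodide A3, a carbonyl unit and the alkenylboronate A4 are joined in one palladium-catalysed carbonylative cross-coupling to give the protected 8-acylflavanone A5; no ring is formed.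
- For it: the enone arrives under non-acidic conditions while both neighbouring oxygens are capped, so it cannot close to a chromanone in that step. C2 is taken over from an existing (S)-flavanone and need not be created. After deprotection the free C6 could take the bridge by alkylation with 7.
- Against it: A3 requires an iodination that tells C8 from C6 on a ring A in which both are activated alike. The base and heat of a boron-based carbonylative coupling act on a flavanone whose ring C opens by retro-oxa-Michael reaction, which puts C2 at risk. The aryl–palladium centre is flanked by two ortho substituents. Afterwards the acetal groups of A5 must be removed with acid beside the new enone and its ortho oxygen, and the bridge must be installed on the unprotected, base-sensitive product.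
- Comparison: in step count and in the origin of the stereocentre this alternative is stronger than the chosen route. The chosen strategy has no C6/C8 decision at all, since the order of substituents on ring A is fixed before the ring exists, and it makes the stereocentre after the last heated step. It borrows the idea of carbonyl insertion, but at C4a, before C2 exists and without added base.

**Alternative 3:** Ring C is cut at C3–C4. In the forward direction a carbene catalyst generated from a thiazolium salt adds to the aldehyde group of A6; the resulting acyl-anion equivalent displaces the primary sulfonate within the same molecule (6-exo-tet) and closes ring C to give A7.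
- For it: the stereocentre is made earlier, in the ether A6, and takes no part in the closure, so the oxa-Michael equilibrium that threatens C2 is avoided in that step. Conditions are mild.
- Against it: A7 carries neither of the two carbon substituents of ring A, so C6 and C8 would still have to be told apart and the enone still introduced by electrophilic acylation of a flavanone. The benzyl ether would later have to be removed in the presence of an enone that hydrogenolysis reduces. A6 itself needs alkylation of a hydrogen-bonded hydroxyl ortho to the aldehyde by a secondary benzylic electrophile. Alkylation of an acyl-anion equivalent by a sulfonate has narrow precedent.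
- Comparison: on keeping C2 intact during ring closure it is at least as good as the chosen route. It solves ring C and leaves ring A, the hard part, untouched, whereas the chosen strategy settles ring A first.

Key step: step 6

Assumption: the quinidine-derived thiourea of step 10 is taken to direct the phenoxide to the Si face of the chalcone β-carbon (2S); should it favour the Re face, its quinine-derived pseudoenantiomer replaces it and nothing else changes.

## Route

Step 1
Reactants: 1 pentan-3-one
Product: 2 trimethyl(pent-2-en-3-yloxy)silane (E/Z mixture)
Conditions: LiN(i-Pr)2, THF, −78 °C; TMSCl, −78 °C → rt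
Reagents that add atoms: chlorotrimethylsilane (TMSCl), C[Si](C)(C)Cl
Why: Enolate formation and O-silylation; 1 is symmetric, so only one constitutional silyl enol ether can form, and its E/Z ratio is of no consequence because the double bond ends up inside the pyranone ring.

Step 2
Reactants: 2 trimethyl(pent-2-en-3-yloxy)silane; 3 malonyl dichloride
Product: 5 6-ethyl-4-hydroxy-5-methyl-2H-pyran-2-one, via diketo acid chloride 4 (not isolated)
Conditions: Et2O, −78 °C → rt
Reagents that add atoms: none
Why: C-Acylation of the silyl enol ether by one acid chloride group gives 4, whose enol oxygen closes onto the second acid chloride (lactonisation, 6-exo-trig) to the 4-hydroxypyran-2-one; this pyranone synthesis from ketone silyl enol ethers and malonyl dichloride is established. The ethyl group at C6 and the methyl group at C5 are the two halves of the symmetric ketone, so their positions are fixed.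

Step 3
Reactants: 5 6-ethyl-4-hydroxy-5-methyl-2H-pyran-2-one; 6 N,N-dimethylmethyleneiminium iodide
Product: 7 [(6-ethyl-4-hydroxy-5-methyl-2-oxo-2H-pyran-3-yl)methyl]dimethylammonium iodide
Conditions: MeCN, 0 °C → rt, no base; salt collected by filtration
Reagents that add atoms: none
Why: Mannich reaction at C3, the only free and the most nucleophilic carbon of the 4-hydroxypyran-2-one. It is run without base so that the product separates as its ammonium salt and cannot eliminate to the methylidene dione before the partner is present.

Step 4
Reactants: 8 4-hydroxy-6-methyl-2H-pyran-2-one; 9 methyl 3-methylbut-2-enoate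
Product: 10 4-hydroxy-6-(4-methyl-2-oxopent-3-en-1-yl)-2H-pyran-2-one
Conditions: 8 (2.1 equiv), LiN(i-Pr)2 (4.2 equiv), THF, −78 → −10 °C; 9 (1.0 equiv), −78 → 0 °C; aq HCl
Reagents that add atoms: none
Why: Claisen-type C-acylation of the dilithium salt of 8 at its exocyclic carbanion, the only carbon nucleophile of the dianion, a known way to 6-(2-oxoalkyl)-4-hydroxypyran-2-ones. The second equivalent of dianion takes up the acidic proton of the product, so no free amide base remains to deprotonate the γ-methyl groups of 9, and conjugate addition is disfavoured at the β,β-disubstituted carbon.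

Step 5
Reactants: 7 [(6-ethyl-4-hydroxy-5-methyl-2-oxo-2H-pyran-3-yl)methyl]dimethylammonium iodide; 10 4-hydroxy-6-(4-methyl-2-oxopent-3-en-1-yl)-2H-pyran-2-one
Product: 12 3-[(6-ethyl-4-hydroxy-5-methyl-2-oxo-2H-pyran-3-yl)methyl]-4-hydroxy-6-(4-methyl-2-oxopent-3-en-1-yl)-2H-pyran-2-one, via methylidene pyrandione 11 (not isolated)
Conditions: Et3N (1.1 equiv), MeCN, 0 °C → rt, 7 added in portions to 10; then 1 M HCl
Reagents that add atoms: none
Why: Base frees the Mannich base, which loses dimethylamine to the Knoevenagel-type acceptor 11; this is trapped at once by the C3 enolate of 10 (Michael addition). Because the one-carbon unit is attached to one partner beforehand, the unsymmetrical dimer should form in place of the statistical mixture, and in the weakly basic medium the side-chain methylene of 10, far less acidic than the ring enol, stays out of play.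

Step 6
Reactants: 12 3-[(6-ethyl-4-hydroxy-5-methyl-2-oxo-2H-pyran-3-yl)methyl]-4-hydroxy-6-(4-methyl-2-oxopent-3-en-1-yl)-2H-pyran-2-one
Product: 14 6-ethyl-4-hydroxy-5-methyl-3-{[2,4,6-trihydroxy-3-(3-methylbut-2-enoyl)phenyl]methyl}-2H-pyran-2-one, via triketo ester 13 (not isolated)
Conditions: Mg(OMe)2 (6 equiv), degassed MeOH, Ar, 50 °C → reflux; then poured into cold 1 M HCl
Reagents that add atoms: none
Why: The magnesium alkoxide converts 12 into its polyanion, and methoxide opens the lactone of the ring that carries the acylmethyl arm to the magnesium-chelated 3,5,7-triketo ester 13 (ester C1, C2 bearing the pyranonylmethyl group, ketones at C3, C5 and C7). The C6 carbanion of 13, stabilised by the two flanking ketones, adds to the ester carbonyl in a Claisen condensation, a 6-exo-trig closure that makes the bond which becomes C7–C8 of the target; loss of methoxide and enolisation give ring A as the trihydroxybenzene. This is the known base-induced recyclisation of 6-(2-oxoalkyl)-4-hydroxypyran-2-ones, masked 3,5,7-triketo esters, to acylphloroglucinols, applied here to a 3-substituted pyranone. No stereocentre is formed, since the only sp3 centre of 13 is lost on aromatisation. The step needs Claisen and not aldol closure: attack of C2 on the C7 ketone would create a ring carbon bearing both the ester and the pyranonylmethyl group, which cannot dehydrate to an arene and reverts by retro-aldol reaction, whereas the Claisen product is drained off as an aromatic magnesium phenoxide, and chelation of the 1,3-dicarbonyl units by magnesium holds the chain in the folded shape this closure requires. The acyl group, the oxygen from the former lactone carbonyl and the methylene-bearing carbon end up contiguous by construction, and the former C5 of the pyranone remains as the one unsubstituted ring carbon. The second pyranone has no carbon flanked by two carbonyl groups within six-ring distance of its lactone carbonyl and so cannot form a carbocycle, though it may be methanolysed reversibly. The β,β-disubstituted enone resists conjugate addition of methoxide, and closure of an ortho phenoxide onto it is disfavoured while the ring is a polyanion, so the mixture is quenched cold and fast into dilute acid.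

Step 7
Reactants: 14 6-ethyl-4-hydroxy-5-methyl-3-{[2,4,6-trihydroxy-3-(3-methylbut-2-enoyl)phenyl]methyl}-2H-pyran-2-one
Product: 15 4-[(tert-butyldimethylsilyl)oxy]-3-({6-[(tert-butyldimethylsilyl)oxy]-2,4-dihydroxy-3-(3-methylbut-2-enoyl)phenyl}methyl)-6-ethyl-5-methyl-2H-pyran-2-one
Conditions: TBSCl (2.1 equiv), imidazole, DMF, −10 → 0 °C
Reagents that add atoms: tert-butyldimethylsilyl chloride (TBSCl), CC(C)(C)[Si](C)(C)Cl
Why: Silylation is expected to follow acidity and freedom from chelation: the pyranone enol and the ring-A hydroxyl para to the ketone (the future C5–OH) are the two most acidic hydroxyls, while the two hydroxyls ortho to the ketone are less acidic and take turns in a six-membered hydrogen bond to it. Capping the para hydroxyl leaves one free hydroxyl beside the unsubstituted ring carbon, and capping the enol removes a proton that would neutralise the amine catalyst of step 10.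

Step 8
Reactants: 15 4-[(tert-butyldimethylsilyl)oxy]-3-({6-[(tert-butyldimethylsilyl)oxy]-2,4-dihydroxy-3-(3-methylbut-2-enoyl)phenyl}methyl)-6-ethyl-5-methyl-2H-pyran-2-one
Product: 16 4-[(tert-butyldimethylsilyl)oxy]-3-({6-[(tert-butyldimethylsilyl)oxy]-2,4-dihydroxy-5-iodo-3-(3-methylbut-2-enoyl)phenyl}methyl)-6-ethyl-5-methyl-2H-pyran-2-one
Conditions: NIS (1.05 equiv), MeCN, 0 °C, dark
Reagents that add atoms: N-iodosuccinimide (NIS), O=C1CCC(=O)N1I
Why: Electrophilic aromatic iodination at the single unsubstituted carbon of ring A, which is ortho or para to three oxygen substituents; both carbon positions of the pyranone are substituted and the enone is electron-poor, so no other site competes.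

Step 9
Reactants: 16 4-[(tert-butyldimethylsilyl)oxy]-3-({6-[(tert-butyldimethylsilyl)oxy]-2,4-dihydroxy-5-iodo-3-(3-methylbut-2-enoyl)phenyl}methyl)-6-ethyl-5-methyl-2H-pyran-2-one; 17 (E)-tributyl(2-phenylethenyl)stannane
Product: 18 4-[(tert-butyldimethylsilyl)oxy]-3-({6-[(tert-butyldimethylsilyl)oxy]-2,4-dihydroxy-3-(3-methylbut-2-enoyl)-5-[(2E)-3-phenylprop-2-enoyl]phenyl}methyl)-6-ethyl-5-methyl-2H-pyran-2-one
Conditions: CO (3 atm), PdCl2(PPh3)2 (5 mol %), THF, 60 °C
Reagents that add atoms: carbon monoxide, [C-]#[O+]
Why: Carbonylative Stille coupling: the precatalyst is reduced to zerovalent palladium, which inserts into the C–I bond; CO insertion is favoured over direct transmetalation at an aryl group with two ortho substituents, and transfer of the styryl group with retention of its E geometry followed by reductive elimination gives the 2′-hydroxychalcone. The conditions are neutral, so the enone, the silyl ethers and the methylene bridge, all of which a Lewis-acid acylation would endanger, are left alone.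

Step 10
Reactants: 18 4-[(tert-butyldimethylsilyl)oxy]-3-({6-[(tert-butyldimethylsilyl)oxy]-2,4-dihydroxy-3-(3-methylbut-2-enoyl)-5-[(2E)-3-phenylprop-2-enoyl]phenyl}methyl)-6-ethyl-5-methyl-2H-pyran-2-one
Product: 19 4-[(tert-butyldimethylsilyl)oxy]-3-{[(2S)-5-[(tert-butyldimethylsilyl)oxy]-7-hydroxy-8-(3-methylbut-2-enoyl)-4-oxo-2-phenyl-3,4-dihydro-2H-chromen-6-yl]methyl}-6-ethyl-5-methyl-2H-pyran-2-one
Conditions: N-[3,5-bis(trifluoromethyl)phenyl]-N′-[(9R)-6′-methoxycinchonan-9-yl]thiourea (10 mol %), toluene, −20 → 0 °C
Reagents that add atoms: none
Why: Intramolecular oxa-Michael addition (6-endo-trig) of a 2′-hydroxychalcone under bifunctional cinchona-thiourea catalysis: the quinuclidine nitrogen deprotonates the one free hydroxyl ortho to the cinnamoyl group while the thiourea binds the chalcone carbonyl, and the chiral pocket directs the phenoxide to the Si face of the β-carbon, which makes C2 S. The silyloxy group on the other ortho position excludes the regioisomeric ring closure and the uncatalysed closure typical of 2′,6′-dihydroxychalcones, and the mono-substituted, phenyl-bearing β-carbon of the chalcone is a far better acceptor than the β,β-dimethyl carbon of the other enone.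

Step 11
Reactants: 19 4-[(tert-butyldimethylsilyl)oxy]-3-{[(2S)-5-[(tert-butyldimethylsilyl)oxy]-7-hydroxy-8-(3-methylbut-2-enoyl)-4-oxo-2-phenyl-3,4-dihydro-2H-chromen-6-yl]methyl}-6-ethyl-5-methyl-2H-pyran-2-one
Product: 20 6-ethyl-4-hydroxy-3-{[(2S)-5,7-dihydroxy-8-(3-methylbut-2-enoyl)-4-oxo-2-phenyl-3,4-dihydro-2H-chromen-6-yl]methyl}-5-methyl-2H-pyran-2-one
Conditions: TBAF, AcOH (1:1, 2.5 equiv), THF, 0 °C
Reagents that add atoms: none
Why: Fluoride cleaves the aryl and the enol silyl ether at 0 °C, and acetic acid protonates the phenoxide and the pyranone enolate as they are released, so that ring C is not opened (C2 keeps its configuration) and the C7 hydroxyl does not add to the enone.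

## Compound list

1 | pentan-3-one | CCC(=O)CC | starting material
2 | trimethyl(pent-2-en-3-yloxy)silane (E/Z mixture) | CC=C(CC)O[Si](C)(C)C | intermediate
3 | malonyl dichloride (propanedioyl dichloride) | O=C(Cl)CC(=O)Cl | starting material
4 | 4-methyl-3,5-dioxoheptanoyl chloride (formed in the flask) | CCC(=O)C(C)C(=O)CC(=O)Cl | intermediate
5 | 6-ethyl-4-hydroxy-5-methyl-2H-pyran-2-one | CCc1oc(=O)cc(O)c1C | intermediate
6 | N,N-dimethylmethyleneiminium iodide | C=[N+](C)C.[I-] | starting material
7 | [(6-ethyl-4-hydroxy-5-methyl-2-oxo-2H-pyran-3-yl)methyl]dimethylammonium iodide | CCc1oc(=O)c(C[NH+](C)C)c(O)c1C.[I-] | intermediate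
8 | 4-hydroxy-6-methyl-2H-pyran-2-one | Cc1cc(O)cc(=O)o1 | starting material
9 | methyl 3-methylbut-2-enoate | COC(=O)C=C(C)C | starting material
10 | 4-hydroxy-6-(4-methyl-2-oxopent-3-en-1-yl)-2H-pyran-2-one | O=c1cc(O)cc(CC(=O)C=C(C)C)o1 | intermediate
11 | 6-ethyl-5-methyl-3-methylidene-2H-pyran-2,4(3H)-dione (formed in the flask) | CCC1=C(C)C(=O)C(=C)C(=O)O1 | intermediate
12 | 3-[(6-ethyl-4-hydroxy-5-methyl-2-oxo-2H-pyran-3-yl)methyl]-4-hydroxy-6-(4-methyl-2-oxopent-3-en-1-yl)-2H-pyran-2-one | CCc1oc(=O)c(Cc2c(O)cc(CC(=O)C=C(C)C)oc2=O)c(O)c1C | intermediate
13 | methyl 2-[(6-ethyl-4-hydroxy-5-methyl-2-oxo-2H-pyran-3-yl)methyl]-9-methyl-3,5,7-trioxodec-8-enoate (formed in the flask as its magnesium chelate) | COC(=O)C(Cc1c(O)c(C)c(CC)oc1=O)C(=O)CC(=O)CC(=O)C=C(C)C | intermediate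
14 | 6-ethyl-4-hydroxy-5-methyl-3-{[2,4,6-trihydroxy-3-(3-methylbut-2-enoyl)phenyl]methyl}-2H-pyran-2-one | CCc1oc(=O)c(Cc2c(O)cc(O)c(C(=O)C=C(C)C)c2O)c(O)c1C | intermediate
15 | 4-[(tert-butyldimethylsilyl)oxy]-3-({6-[(tert-butyldimethylsilyl)oxy]-2,4-dihydroxy-3-(3-methylbut-2-enoyl)phenyl}methyl)-6-ethyl-5-methyl-2H-pyran-2-one | CCc1oc(=O)c(Cc2c(O[Si](C)(C)C(C)(C)C)cc(O)c(C(=O)C=C(C)C)c2O)c(O[Si](C)(C)C(C)(C)C)c1C | intermediate
16 | 4-[(tert-butyldimethylsilyl)oxy]-3-({6-[(tert-butyldimethylsilyl)oxy]-2,4-dihydroxy-5-iodo-3-(3-methylbut-2-enoyl)phenyl}methyl)-6-ethyl-5-methyl-2H-pyran-2-one | CCc1oc(=O)c(Cc2c(O[Si](C)(C)C(C)(C)C)c(I)c(O)c(C(=O)C=C(C)C)c2O)c(O[Si](C)(C)C(C)(C)C)c1C | intermediate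
17 | (E)-tributyl(2-phenylethenyl)stannane | CCCC[Sn](CCCC)(CCCC)/C=C/c1ccccc1 | starting material
18 | 4-[(tert-butyldimethylsilyl)oxy]-3-({6-[(tert-butyldimethylsilyl)oxy]-2,4-dihydroxy-3-(3-methylbut-2-enoyl)-5-[(2E)-3-phenylprop-2-enoyl]phenyl}methyl)-6-ethyl-5-methyl-2H-pyran-2-one | CCc1oc(=O)c(Cc2c(O[Si](C)(C)C(C)(C)C)c(C(=O)/C=C/c3ccccc3)c(O)c(C(=O)C=C(C)C)c2O)c(O[Si](C)(C)C(C)(C)C)c1C | intermediate
19 | 4-[(tert-butyldimethylsilyl)oxy]-3-{[(2S)-5-[(tert-butyldimethylsilyl)oxy]-7-hydroxy-8-(3-methylbut-2-enoyl)-4-oxo-2-phenyl-3,4-dihydro-2H-chromen-6-yl]methyl}-6-ethyl-5-methyl-2H-pyran-2-one | CCc1oc(=O)c(Cc2c(O)c(C(=O)C=C(C)C)c3c(c2O[Si](C)(C)C(C)(C)C)C(=O)C[C@@H](c2ccccc2)O3)c(O[Si](C)(C)C(C)(C)C)c1C | intermediate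
20 | 6-ethyl-4-hydroxy-3-{[(2S)-5,7-dihydroxy-8-(3-methylbut-2-enoyl)-4-oxo-2-phenyl-3,4-dihydro-2H-chromen-6-yl]methyl}-5-methyl-2H-pyran-2-one | CCc1oc(=O)c(Cc2c(O)c(C(=O)C=C(C)C)c3c(c2O)C(=O)C[C@@H](c2ccccc2)O3)c(O)c1C | target

## Step count and least certain steps

Total: 11 steps. Longest linear sequence: 10 steps (1 → 2 → 5 → 7 → 12 → 14 → 15 → 16 → 18 → 19 → 20; steps 1, 2, 3, 5, 6, 7, 8, 9, 10, 11).

**Step 6 (key step).** The most likely failure is methanolysis of the second lactone alongside the wanted ring opening: the 6-ethyl-5-methylpyranone would then remain as an open 3,5-diketo ester that does not close again on acidification, or acylates the neighbouring phenol. Next come retro-Michael cleavage of the methylene bridge in hot alkoxide, with recombination to symmetrical dimers, and addition of an ortho phenoxide to the enone while the mixture passes through neutral pH on quenching. Fallback: the order of ring formation and bridging is reversed. Pyranone 10 alone is recyclised with Mg(OMe)2 in methanol, the plain case of this reaction with no second lactone and no bridge present, to 3-methyl-1-(2,4,6-trihydroxyphenyl)but-2-en-1-one F1. One of its two equivalent free ring carbons is then alkylated with the methylidene dione 11 released from salt 7 by Et3N in MeCN. This fallback sets out from 10 and comes back to the route at 14.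

**Step 10.** Poor facial selectivity is the main risk, because the reacting hydroxyl is hydrogen-bonded to two carbonyl groups and may not sit in the catalyst as a simple 2′-hydroxychalcone does. Incomplete conversion through reversibility, and addition of the same phenoxide to the dimethyl enone, which is held close to it, are the other risks. Fallback: C2 is set by carbon–carbon bond formation. Iodide 16 is coupled under CO with (Z)-tributyl(2-ethoxyethenyl)stannane and PdCl2(PPh3)2 to the (Z)-3-ethoxypropenoyl ketone F2. With pyridinium p-toluenesulfonate F2 loses ethanol and closes onto its only free ortho hydroxyl to the chromone F3. Asymmetric conjugate addition of phenylboronic acid to F3, catalysed by Pd(OCOCF3)2 (divalent palladium) and the enantiomer of the pyridine–oxazoline ligand t-BuPyOx that leads to 2S, then gives 19; the acyclic β,β-disubstituted enone is not a substrate for this arylation. This fallback sets out from 16 and comes back at 19.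

**Step 9.** The coupling may fail through direct coupling without CO insertion, slow oxidative addition at an iodide flanked by two oxygen substituents, protodestannylation of 17 by the acidic phenols, or thermal closure of a hydroxyl onto the enone during the hours at 60 °C. Fallback without CO: Stille coupling of 16 with tributyl(1-ethoxyvinyl)stannane gives the aryl enol ether F4, which aqueous oxalic acid hydrolyses to the methyl ketone F5. N,N-Dimethylformamide dimethyl acetal converts F5 into the enaminone F6, which closes to the chromone F3 with loss of dimethylamine on mild acid; F3 is carried on as in the fallback for step 10. This fallback sets out from 16 and comes back at 19.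

**Step 7.** The risk is loss of site selectivity: the hydroxyl next to the free ring carbon, when it is not the one engaged in the hydrogen bond to the ketone, may be silylated in place of or in addition to the more hindered para hydroxyl, which would block the oxygen needed for ring C. Fallback: the para hydroxyl is protected at a stage where it is unique. Pyranone 10 is recyclised alone to 3-methyl-1-(2,4,6-trihydroxyphenyl)but-2-en-1-one F1, as in the fallback for step 6. In F1 the hydroxyl para to the ketone is the only one not hydrogen-bonded and has no ortho substituent, so one equivalent of TBSCl with imidazole should give the 4-O-silyl ether F7. Alkylation of F7 with 11 generated from 7 gives the mono-silyl analogue of 14, F8, and silylation of its pyranone enol, the most acidic hydroxyl left, gives 15. This fallback sets out from 10 and comes back at 15.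

**Step 4.** Proton transfer from the γ-methyl groups of 9 to the dianion in place of acylation, and sluggish acylation by a conjugated ester, are the likely problems. Fallback: aldol addition of the same dianion of 8 to 3-methylbut-2-enal (fast 1,2-addition, no acidic product, so one equivalent of dianion suffices) gives the racemic allylic alcohol 4-hydroxy-6-(2-hydroxy-4-methylpent-3-en-1-yl)-2H-pyran-2-one F9, which MnO2 in CH2Cl2 oxidises to the enone. This fallback sets out from 8 and comes back at 10.

## Further compounds

F1 | step 6 | 3-methyl-1-(2,4,6-trihydroxyphenyl)but-2-en-1-one | CC(C)=CC(=O)c1c(O)cc(O)cc1O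
F2 | step 10 | 4-[(tert-butyldimethylsilyl)oxy]-3-({6-[(tert-butyldimethylsilyl)oxy]-5-[(2Z)-3-ethoxyprop-2-enoyl]-2,4-dihydroxy-3-(3-methylbut-2-enoyl)phenyl}methyl)-6-ethyl-5-methyl-2H-pyran-2-one | CCc1oc(=O)c(Cc2c(O[Si](C)(C)C(C)(C)C)c(C(=O)/C=C\OCC)c(O)c(C(=O)C=C(C)C)c2O)c(O[Si](C)(C)C(C)(C)C)c1C
F3 | step 10 | 4-[(tert-butyldimethylsilyl)oxy]-3-{[5-[(tert-butyldimethylsilyl)oxy]-7-hydroxy-8-(3-methylbut-2-enoyl)-4-oxo-4H-chromen-6-yl]methyl}-6-ethyl-5-methyl-2H-pyran-2-one | CCc1oc(=O)c(Cc2c(O)c(C(=O)C=C(C)C)c3occc(=O)c3c2O[Si](C)(C)C(C)(C)C)c(O[Si](C)(C)C(C)(C)C)c1C
F4 | step 9 | 4-[(tert-butyldimethylsilyl)oxy]-3-({6-[(tert-butyldimethylsilyl)oxy]-5-(1-ethoxyethenyl)-2,4-dihydroxy-3-(3-methylbut-2-enoyl)phenyl}methyl)-6-ethyl-5-methyl-2H-pyran-2-one | CCc1oc(=O)c(Cc2c(O[Si](C)(C)C(C)(C)C)c(C(=C)OCC)c(O)c(C(=O)C=C(C)C)c2O)c(O[Si](C)(C)C(C)(C)C)c1C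
F5 | step 9 | 3-({5-acetyl-6-[(tert-butyldimethylsilyl)oxy]-2,4-dihydroxy-3-(3-methylbut-2-enoyl)phenyl}methyl)-4-[(tert-butyldimethylsilyl)oxy]-6-ethyl-5-methyl-2H-pyran-2-one | CCc1oc(=O)c(Cc2c(O[Si](C)(C)C(C)(C)C)c(C(C)=O)c(O)c(C(=O)C=C(C)C)c2O)c(O[Si](C)(C)C(C)(C)C)c1C
F6 | step 9 | 4-[(tert-butyldimethylsilyl)oxy]-3-({6-[(tert-butyldimethylsilyl)oxy]-5-[(2E)-3-(dimethylamino)prop-2-enoyl]-2,4-dihydroxy-3-(3-methylbut-2-enoyl)phenyl}methyl)-6-ethyl-5-methyl-2H-pyran-2-one | CCc1oc(=O)c(Cc2c(O[Si](C)(C)C(C)(C)C)c(C(=O)/C=C/N(C)C)c(O)c(C(=O)C=C(C)C)c2O)c(O[Si](C)(C)C(C)(C)C)c1C
F7 | step 7 | 1-{4-[(tert-butyldimethylsilyl)oxy]-2,6-dihydroxyphenyl}-3-methylbut-2-en-1-one | CC(C)=CC(=O)c1c(O)cc(O[Si](C)(C)C(C)(C)C)cc1O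
F8 | step 7 | 3-({6-[(tert-butyldimethylsilyl)oxy]-2,4-dihydroxy-3-(3-methylbut-2-enoyl)phenyl}methyl)-6-ethyl-4-hydroxy-5-methyl-2H-pyran-2-one | CCc1oc(=O)c(Cc2c(O[Si](C)(C)C(C)(C)C)cc(O)c(C(=O)C=C(C)C)c2O)c(O)c1C
F9 | step 4 | 4-hydroxy-6-(2-hydroxy-4-methylpent-3-en-1-yl)-2H-pyran-2-one (racemic) | O=c1cc(O)cc(CC(O)C=C(C)C)o1
A1 | alternative 1 | (S)-3-(4-formyl-3,5-dihydroxyphenoxy)-3-phenylpropanoic acid | O=C(O)C[C@@H](c1ccccc1)Oc1cc(O)c(C=O)c(O)c1
A2 | alternative 1 | (S)-6-formyl-5,7-dihydroxyflavanone | O=Cc1c(O)cc2c(c1O)C(=O)C[C@@H](c1ccccc1)O2
A3 | alternative 2 | (S)-8-iodo-5,7-bis(methoxymethoxy)flavanone | O=C1C[C@@H](c2ccccc2)Oc2c(I)c(OCOC)cc(OCOC)c12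
A4 | alternative 2 | 4,4,5,5-tetramethyl-2-(2-methylprop-1-en-1-yl)-1,3,2-dioxaborolane | CC(C)=CB1OC(C)(C)C(C)(C)O1
A5 | alternative 2 | (S)-5,7-bis(methoxymethoxy)-8-(3-methylbut-2-enoyl)flavanone | O=C1C[C@@H](c2ccccc2)Oc2c(C(=O)C=C(C)C)c(OCOC)cc(OCOC)c12
A6 | alternative 3 | (R)-2-[5-(benzyloxy)-2-formyl-3-hydroxyphenoxy]-2-phenylethyl 4-methylbenzenesulfonate | Cc1ccc(cc1)S(=O)(=O)OC[C@@H](c1ccccc1)Oc1cc(OCc2ccccc2)cc(O)c1C=O
A7 | alternative 3 | (S)-7-(benzyloxy)-5-hydroxyflavanone | O=C1C[C@@H](c2ccccc2)Oc2cc(OCc3ccccc3)cc(O)c12
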